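**Retrosynthetic overview**
- Feature used: ring B is a 1,2,4-trisubstituted phenol. Its oxygen-bearing C4' lies para to C1' (bonded to C2 of pyranone ring C, unit 1) and ortho to C3' (bonded to C3 of pyranone ring E, unit 2). A 2-silyloxydiene and an acceptor alkyne leave exactly this pattern.
- Key disconnection: after O-deprotection, ring B is opened at C1'–C2' and C5'–C6' (retro-aromatisation, retro-[4+2]). The pieces are a 2-ethynylchromone (rings A and C, supplies C1' and C6') and a 3-(3-silyloxybuta-1,3-dien-2-yl)flavone (rings D, E and F, supplies C2'–C5').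
- Alkyne branch: ring C is closed on a ring A acetophenone by oxalate Claisen condensation and cyclodehydration, then CO2Et → CH2OH → CHO → C≡CH by an aprotic diazo homologation.
- Diene branch: ring E is closed by aroylation and cyclodehydration of an α-allyl ring D ketone. Only afterwards is allyl converted to acetonyl (Wacker), α-methylenated and O-silylated, so no free 1,4-diketone meets the ring-closing acid and no Friedel–Crafts step is run on benzyl ethers.
- Ring order: C and E in parallel branches (A, D and F are purchased), B last, then fluoride and hydrogenolysis.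

Key step: step 11

Assumption: the target SMILES carries no stereodescriptor, so the hindered C3'–C3 axis is treated as configurationally undefined and no atroposelection is attempted.

**Step 1**
Reactants: 1 1-(2,6-dihydroxy-4-methoxyphenyl)ethan-1-one
Product: 2 1-[2-(benzyloxy)-6-hydroxy-4-methoxyphenyl]ethan-1-one
Conditions: BnBr (1.0 equiv), K2CO3 (1.1 equiv), acetone, reflux
Reagents that add atoms: benzyl bromide, BrCc1ccccc1
Why: Williamson etherification should stop at the mono-ether, because the two phenols are equivalent and the remaining OH is held in a strong hydrogen bond to the ketone, which lowers its nucleophilicity.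

**Step 2**
Reactants: 2 1-[2-(benzyloxy)-6-hydroxy-4-methoxyphenyl]ethan-1-one
Product: 4 ethyl 5-(benzyloxy)-7-methoxy-4-oxo-4H-chromene-2-carboxylate, via diketo ester 3 (not isolated)
Conditions: (CO2Et)2 (3 equiv), NaOEt (4 equiv), EtOH, reflux; then conc. HCl to pH 1, 70 °C, short heating
Reagents that add atoms: diethyl oxalate, CCOC(=O)C(=O)OCC
Why: Crossed Claisen condensation of the methyl ketone enolate with non-enolisable diethyl oxalate gives the 2,4-dioxo ester, whose phenol adds to the C2 ketone and loses water under acid (classical chromone-2-carboxylate cyclodehydration), closing ring C.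

**Step 3**
Reactants: 4 ethyl 5-(benzyloxy)-7-methoxy-4-oxo-4H-chromene-2-carboxylate
Product: 5 5-(benzyloxy)-2-(hydroxymethyl)-7-methoxy-4H-chromen-4-one
Conditions: NaBH4 (1.5 equiv), THF/EtOH, 0 °C
Reagents that add atoms: none
Why: Chemoselective borohydride reduction should stop at the primary allylic alcohol, because the ester sits on the electron-poor C2 and is activated, whereas the C4 carbonyl is a vinylogous ester further deactivated by the 5- and 7-alkoxy donors.

**Step 4**
Reactants: 5 5-(benzyloxy)-2-(hydroxymethyl)-7-methoxy-4H-chromen-4-one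
Product: 6 5-(benzyloxy)-7-methoxy-4-oxo-4H-chromene-2-carbaldehyde
Conditions: Dess–Martin periodinane (1.2 equiv), CH2Cl2, 0 °C to rt
Reagents that add atoms: none
Why: Dess–Martin oxidation takes the primary allylic alcohol to the aldehyde under anhydrous, nearly neutral conditions, so neither over-oxidation nor attack of a nucleophile on ring C is expected.

**Step 5**
Reactants: 6 5-(benzyloxy)-7-methoxy-4-oxo-4H-chromene-2-carbaldehyde
Product: 7 5-(benzyloxy)-2-ethynyl-7-methoxy-4H-chromen-4-one
Conditions: Me3SiCHN2 (1.15 equiv), n-BuLi (1.1 equiv), THF, −78 °C; add 6, −78 °C to rt; then AcOH (1.2 equiv)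
Reagents that add atoms: (trimethylsilyl)diazomethane, C[Si](C)(C)C=[N+]=[N-]
Why: Colvin rearrangement (aprotic Seyferth–Gilbert-type homologation): the lithiated diazomethane adds at −78 °C to the aldehyde, by far the most electrophilic site, Peterson-type loss of silanolate and then of N2 gives an alkylidene carbene whose 1,2-hydrogen shift delivers the terminal alkyne, and the absence of methanol and carbonate spares C2 of ring C and the new acceptor alkyne from conjugate addition.

**Step 6**
Reactants: 8 1-[2,4-bis(benzyloxy)-6-hydroxyphenyl]ethan-1-one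
Product: 9 1-[2,4-bis(benzyloxy)-6-hydroxyphenyl]pent-4-en-1-one
Conditions: LiN(i-Pr)2 (2.2 equiv), THF, −78 to −20 °C; allyl bromide (1.05 equiv), −78 to 0 °C; then 1 M HCl
Reagents that add atoms: allyl bromide, C=CCBr
Why: Alkylation of the dilithio phenoxide–enolate dianion takes place at the far more nucleophilic enolate carbon (SN2 on allyl bromide), while the chelated lithium phenoxide stays inert at low temperature.

**Step 7**
Reactants: 9 1-[2,4-bis(benzyloxy)-6-hydroxyphenyl]pent-4-en-1-one; 10 4-(benzyloxy)benzoyl chloride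
Product: 12 3-allyl-5,7-bis(benzyloxy)-2-[4-(benzyloxy)phenyl]-4H-chromen-4-one, via allyl 1,3-diketone 11 (not isolated)
Conditions: LiN(SiMe3)2 (3.2 equiv), THF, −78 to −10 °C; 10 (1.05 equiv), −78 °C to rt; 1 M HCl quench, solvent exchange; p-TsOH·H2O (0.2 equiv), toluene, 90 °C
Reagents that add atoms: none
Why: Aroylation of the dianion at carbon, or at the phenoxide followed by a Baker–Venkataraman acyl shift under the excess base, converge on the same 1,3-diketone, and acid-catalysed cyclodehydration (phenol onto the aroyl carbonyl, loss of water) closes ring E with the allyl group at C3.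

**Step 8**
Reactants: 12 3-allyl-5,7-bis(benzyloxy)-2-[4-(benzyloxy)phenyl]-4H-chromen-4-one
Product: 13 5,7-bis(benzyloxy)-2-[4-(benzyloxy)phenyl]-3-(2-oxopropyl)-4H-chromen-4-one
Conditions: PdCl2 (0.1 equiv), CuCl (1 equiv), O2 (1 atm), DMF/H2O, rt
Reagents that add atoms: water, O
Why: Wacker–Tsuji oxidation: Markovnikov hydroxypalladation of the monosubstituted alkene by divalent palladium and β-hydride elimination give the methyl ketone, CuCl/O2 re-oxidises zerovalent palladium, and the tetrasubstituted ring E double bond and the benzyl ethers are left alone.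

**Step 9**
Reactants: 13 5,7-bis(benzyloxy)-2-[4-(benzyloxy)phenyl]-3-(2-oxopropyl)-4H-chromen-4-one
Product: 15 5,7-bis(benzyloxy)-2-[4-(benzyloxy)phenyl]-3-(3-oxobut-1-en-2-yl)-4H-chromen-4-one, via Mannich base 14 (not isolated)
Conditions: (Me2N)2CH2 (2 equiv), Ac2O (4 equiv), DMF, rt to 60 °C; used without storage
Reagents that add atoms: bis(dimethylamino)methane, CN(C)CN(C)C
Why: Mannich α-methylenation: the iminium acetate released from the aminal is captured by the more stabilised enol of 13, the one conjugated with the C2=C3 bond of ring E, and N-acetylation of the β-amino ketone triggers loss of the amine to give the α-methylene ketone, as is known for arylacetones and deoxybenzoins.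

**Step 10**
Reactants: 15 5,7-bis(benzyloxy)-2-[4-(benzyloxy)phenyl]-3-(3-oxobut-1-en-2-yl)-4H-chromen-4-one
Product: 16 5,7-bis(benzyloxy)-2-[4-(benzyloxy)phenyl]-3-{3-[(tert-butyldimethylsilyl)oxy]buta-1,3-dien-2-yl}-4H-chromen-4-one
Conditions: TBSOTf (1.3 equiv), Et3N (2 equiv), CH2Cl2, 0 °C; cold NaHCO3 work-up, Et3N-deactivated silica
Reagents that add atoms: tert-butyldimethylsilyl triflate, CC(C)(C)[Si](C)(C)OS(=O)(=O)C(F)(F)F
Why: Soft enolisation with a silyl triflate and a tertiary amine can give only one silyl enol ether, because the methyl group is the sole enolisable position left in 15, and the bulky silyl group makes the 2-silyloxydiene robust enough for handling and heating.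

**Step 11**
Reactants: 16 5,7-bis(benzyloxy)-2-[4-(benzyloxy)phenyl]-3-{3-[(tert-butyldimethylsilyl)oxy]buta-1,3-dien-2-yl}-4H-chromen-4-one; 7 5-(benzyloxy)-2-ethynyl-7-methoxy-4H-chromen-4-one
Product: 18 5-(benzyloxy)-2-{3-[5,7-bis(benzyloxy)-2-(4-(benzyloxy)phenyl)-4-oxo-4H-chromen-3-yl]-4-[(tert-butyldimethylsilyl)oxy]phenyl}-7-methoxy-4H-chromen-4-one, via cyclohexa-1,4-diene adduct 17 (not isolated)
Conditions: 7 (1.2 equiv), BHT (0.05 equiv), PhCl (0.5 M), 130 °C, sealed base-washed tube, dark; cool to rt, DDQ (1.2 equiv), rt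
Reagents that add atoms: none
Why: This is a normal-electron-demand Diels–Alder reaction in which the HOMO of 16, largest at the CH2 next to C–OTBS, meets the LUMO of 7, lowered and polarised towards its CH terminus by conjugation through the C2=C3–C4=O enone of ring C, so that C5'–C6' and C1'–C2' form in one concerted, asynchronous event. The closest known reaction type is the addition of 2-silyloxybuta-1,3-dienes to ynones or propiolates followed by DDQ dehydrogenation to para-acyl aryl silyl ethers. Ring B closes by an intermolecular [4+2] cycloaddition, suprafacial on both partners (four carbons from 16, two from 7), to the cyclohexa-1,4-diene 17, from which DDQ takes a hydride at one doubly allylic CH2 and a proton at the other, a process that should leave the Si–O bond and the benzyl ethers intact at room temperature. No stereocentre is created, since the only sp3 carbons of 17 are CH2 groups that end as aromatic CH. The step needs regioselectivity (C4'–O para rather than meta to C1') and chemoselectivity for the alkyne over the C2=C3 bonds of both chromones; the first rests on the silyloxy group being the stronger donor while the flavon-3-yl group is twisted out of the diene plane by its C2 aryl and C4 carbonyl neighbours, the second on the ring double bonds being tri- or tetrasubstituted and deactivated by the ring oxygen. The 2,3-disubstitution penalises the s-trans form at least as much as the s-cis form, so the reactive conformer stays accessible, and BHT, darkness and acid-free glass suppress polymerisation, photocyclisation onto ring F and enol ether hydrolysis.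

**Step 12**
Reactants: 18 protected target (ring B silyl ether, four benzyl ethers)
Product: 19 5-(benzyloxy)-2-{3-[5,7-bis(benzyloxy)-2-(4-(benzyloxy)phenyl)-4-oxo-4H-chromen-3-yl]-4-hydroxyphenyl}-7-methoxy-4H-chromen-4-one
Conditions: Bu4NF (1.2 equiv), AcOH (1.2 equiv), THF, 0 °C
Reagents that add atoms: none
Why: Fluoride-induced cleavage of the aryl silyl ether is driven by the strong Si–F bond, and the acetic acid buffer protonates the phenoxide at once so that neither chromone sees a basic medium.

**Step 13**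
Reactants: 19 5-(benzyloxy)-2-{3-[5,7-bis(benzyloxy)-2-(4-(benzyloxy)phenyl)-4-oxo-4H-chromen-3-yl]-4-hydroxyphenyl}-7-methoxy-4H-chromen-4-one
Product: 20 2-{3-[5,7-dihydroxy-2-(4-hydroxyphenyl)-4-oxo-4H-chromen-3-yl]-4-hydroxyphenyl}-5-hydroxy-7-methoxy-4H-chromen-4-one (target)
Conditions: H2 (1 atm), Pd/C (10 wt %), THF/MeOH, rt, stopped at full debenzylation
Reagents that add atoms: none
Why: Catalytic hydrogenolysis cleaves the four benzylic C–O bonds, while the aryl methyl ether is inert and the aryl-substituted C2=C3 bonds of the two flavone units, being parts of vinylogous esters, are reduced much more slowly.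

**Compound list**
1 | 1-(2,6-dihydroxy-4-methoxyphenyl)ethan-1-one | CC(=O)c1c(O)cc(OC)cc1O | starting material
2 | 1-[2-(benzyloxy)-6-hydroxy-4-methoxyphenyl]ethan-1-one | CC(=O)c1c(O)cc(OC)cc1OCc1ccccc1 | intermediate
3 | ethyl 4-[2-(benzyloxy)-6-hydroxy-4-methoxyphenyl]-2,4-dioxobutanoate | CCOC(=O)C(=O)CC(=O)c1c(O)cc(OC)cc1OCc1ccccc1 | intermediate
4 | ethyl 5-(benzyloxy)-7-methoxy-4-oxo-4H-chromene-2-carboxylate | CCOC(=O)c1cc(=O)c2c(OCc3ccccc3)cc(OC)cc2o1 | intermediate
5 | 5-(benzyloxy)-2-(hydroxymethyl)-7-methoxy-4H-chromen-4-one | OCc1cc(=O)c2c(OCc3ccccc3)cc(OC)cc2o1 | intermediate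
6 | 5-(benzyloxy)-7-methoxy-4-oxo-4H-chromene-2-carbaldehyde | O=Cc1cc(=O)c2c(OCc3ccccc3)cc(OC)cc2o1 | intermediate
7 | 5-(benzyloxy)-2-ethynyl-7-methoxy-4H-chromen-4-one | C#Cc1cc(=O)c2c(OCc3ccccc3)cc(OC)cc2o1 | intermediate
8 | 1-[2,4-bis(benzyloxy)-6-hydroxyphenyl]ethan-1-one | CC(=O)c1c(O)cc(OCc2ccccc2)cc1OCc1ccccc1 | starting material
9 | 1-[2,4-bis(benzyloxy)-6-hydroxyphenyl]pent-4-en-1-one | C=CCCC(=O)c1c(O)cc(OCc2ccccc2)cc1OCc1ccccc1 | intermediate
10 | 4-(benzyloxy)benzoyl chloride | O=C(Cl)c1ccc(OCc2ccccc2)cc1 | starting material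
11 | 2-allyl-1-[2,4-bis(benzyloxy)-6-hydroxyphenyl]-3-[4-(benzyloxy)phenyl]propane-1,3-dione (racemic, enolisable) | C=CCC(C(=O)c1ccc(OCc2ccccc2)cc1)C(=O)c1c(O)cc(OCc2ccccc2)cc1OCc1ccccc1 | intermediate
12 | 3-allyl-5,7-bis(benzyloxy)-2-[4-(benzyloxy)phenyl]-4H-chromen-4-one | C=CCc1c(-c2ccc(OCc3ccccc3)cc2)oc2cc(OCc3ccccc3)cc(OCc3ccccc3)c2c1=O | intermediate
13 | 5,7-bis(benzyloxy)-2-[4-(benzyloxy)phenyl]-3-(2-oxopropyl)-4H-chromen-4-one | CC(=O)Cc1c(-c2ccc(OCc3ccccc3)cc2)oc2cc(OCc3ccccc3)cc(OCc3ccccc3)c2c1=O | intermediate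
14 | 5,7-bis(benzyloxy)-2-[4-(benzyloxy)phenyl]-3-[1-(dimethylamino)-3-oxobutan-2-yl]-4H-chromen-4-one (racemic) | CC(=O)C(CN(C)C)c1c(-c2ccc(OCc3ccccc3)cc2)oc2cc(OCc3ccccc3)cc(OCc3ccccc3)c2c1=O | intermediate
15 | 5,7-bis(benzyloxy)-2-[4-(benzyloxy)phenyl]-3-(3-oxobut-1-en-2-yl)-4H-chromen-4-one | CC(=O)C(=C)c1c(-c2ccc(OCc3ccccc3)cc2)oc2cc(OCc3ccccc3)cc(OCc3ccccc3)c2c1=O | intermediate
16 | 5,7-bis(benzyloxy)-2-[4-(benzyloxy)phenyl]-3-{3-[(tert-butyldimethylsilyl)oxy]buta-1,3-dien-2-yl}-4H-chromen-4-one | C=C(O[Si](C)(C)C(C)(C)C)C(=C)c1c(-c2ccc(OCc3ccccc3)cc2)oc2cc(OCc3ccccc3)cc(OCc3ccccc3)c2c1=O | intermediate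
17 | 5-(benzyloxy)-2-{5-[5,7-bis(benzyloxy)-2-(4-(benzyloxy)phenyl)-4-oxo-4H-chromen-3-yl]-4-[(tert-butyldimethylsilyl)oxy]cyclohexa-1,4-dien-1-yl}-7-methoxy-4H-chromen-4-one | COc1cc(OCc2ccccc2)c2c(=O)cc(C3=CCC(O[Si](C)(C)C(C)(C)C)=C(c4c(-c5ccc(OCc6ccccc6)cc5)oc5cc(OCc6ccccc6)cc(OCc6ccccc6)c5c4=O)C3)oc2c1 | intermediate
18 | 5-(benzyloxy)-2-{3-[5,7-bis(benzyloxy)-2-(4-(benzyloxy)phenyl)-4-oxo-4H-chromen-3-yl]-4-[(tert-butyldimethylsilyl)oxy]phenyl}-7-methoxy-4H-chromen-4-one | COc1cc(OCc2ccccc2)c2c(=O)cc(-c3ccc(O[Si](C)(C)C(C)(C)C)c(-c4c(-c5ccc(OCc6ccccc6)cc5)oc5cc(OCc6ccccc6)cc(OCc6ccccc6)c5c4=O)c3)oc2c1 | intermediate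
19 | 5-(benzyloxy)-2-{3-[5,7-bis(benzyloxy)-2-(4-(benzyloxy)phenyl)-4-oxo-4H-chromen-3-yl]-4-hydroxyphenyl}-7-methoxy-4H-chromen-4-one | COc1cc(OCc2ccccc2)c2c(=O)cc(-c3ccc(O)c(-c4c(-c5ccc(OCc6ccccc6)cc5)oc5cc(OCc6ccccc6)cc(OCc6ccccc6)c5c4=O)c3)oc2c1 | intermediate
20 | 2-{3-[5,7-dihydroxy-2-(4-hydroxyphenyl)-4-oxo-4H-chromen-3-yl]-4-hydroxyphenyl}-5-hydroxy-7-methoxy-4H-chromen-4-one | COc1cc(O)c2c(=O)cc(-c3ccc(O)c(-c4c(-c5ccc(O)cc5)oc5cc(O)cc(O)c5c4=O)c3)oc2c1 | target

**Step count**
Total step count: 13.
Longest linear sequence: 8 steps. Both branches have this length: 1 → 7 in five steps or 8 → 16 in five steps, followed by steps 11–13.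

**Steps most likely to fail**

Step 11 (cycloaddition and aromatisation). The alkyne is activated only through the ring C enone. Cycloaddition may therefore be slower than thermal dimerisation or hydrolysis of the diene, and the regiocontrol exerted by the silyloxy group may erode at the temperature required.
The fallback sets out from 16 and 2 and returns at 18. It keeps the diene but moves the construction of ring C behind that of ring B.
- Diene 16 is heated with methyl propiolate, a directly activated and well-tried dienophile (toluene, 110 °C), to give the cyclohexa-1,4-diene ester F1.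
- DDQ aromatises it in the same flask to the methyl benzoate F2.
- Claisen condensation of the dilithio dianion of 2 (LiN(SiMe3)2, THF, −78 °C to rt) with F2 gives the 1,3-diketone F3.
- p-TsOH in toluene closes ring C to give 18.

Step 5 (aldehyde to alkyne). The diazo anion or the silanolate may add to C2 of ring C or to the newly formed acceptor alkyne (ring opening, pyrazole formation) in competition with the homologation.
The fallback sets out from 6 and returns at 7. It replaces carbene chemistry by olefination and elimination.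
- Corey–Fuchs olefination (CBr4, PPh3, CH2Cl2, 0 °C) gives the dibromoalkene F4.
- Pd(PPh3)4-catalysed hydrogenolysis with Bu3SnH removes the less hindered bromine and gives the (Z)-bromoalkene F5.
- In F5 the vinylic hydrogen and the bromine are anti, so DBU in MeCN should effect E2 elimination to 7 without any organolithium reagent.

Step 9 (α-methylenation). Aminomethylation may occur on the methyl side, a second methylenation may follow, or the α-aryl enone may dimerise by hetero-Diels–Alder reaction while it forms slowly next to the hindered C3.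
The fallback sets out from 8 and 10 and returns at 15. It attaches the four-carbon enone as one piece by cross-coupling.
- Aroylation of the dianion of 8 with 10 (LiN(SiMe3)2, THF) gives the 1,3-diketone F6.
- p-TsOH closes it to tri-O-benzylapigenin F7.
- C3 lithiation (LiN(i-Pr)2, THF, −78 °C) and I2 give the 3-iodoflavone F8.
- Pd(PPh3)4-catalysed hydrostannation of but-3-yn-2-one with Bu3SnH gives the α-stannyl enone F9.
- Stille coupling of F8 with F9 (Pd2(dba)3, AsPh3, CuI, DMF, 50 °C) gives 15.

**Further compounds**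
F1 | step 11 | methyl 5-[5,7-bis(benzyloxy)-2-(4-(benzyloxy)phenyl)-4-oxo-4H-chromen-3-yl]-4-[(tert-butyldimethylsilyl)oxy]cyclohexa-1,4-diene-1-carboxylate | COC(=O)C1=CCC(O[Si](C)(C)C(C)(C)C)=C(c2c(-c3ccc(OCc4ccccc4)cc3)oc3cc(OCc4ccccc4)cc(OCc4ccccc4)c3c2=O)C1
F2 | step 11 | methyl 3-[5,7-bis(benzyloxy)-2-(4-(benzyloxy)phenyl)-4-oxo-4H-chromen-3-yl]-4-[(tert-butyldimethylsilyl)oxy]benzoate | COC(=O)c1ccc(O[Si](C)(C)C(C)(C)C)c(-c2c(-c3ccc(OCc4ccccc4)cc3)oc3cc(OCc4ccccc4)cc(OCc4ccccc4)c3c2=O)c1
F3 | step 11 | 1-[2-(benzyloxy)-6-hydroxy-4-methoxyphenyl]-3-{3-[5,7-bis(benzyloxy)-2-(4-(benzyloxy)phenyl)-4-oxo-4H-chromen-3-yl]-4-[(tert-butyldimethylsilyl)oxy]phenyl}propane-1,3-dione | COc1cc(O)c(C(=O)CC(=O)c2ccc(O[Si](C)(C)C(C)(C)C)c(-c3c(-c4ccc(OCc5ccccc5)cc4)oc4cc(OCc5ccccc5)cc(OCc5ccccc5)c4c3=O)c2)c(OCc2ccccc2)c1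
F4 | step 5 | 5-(benzyloxy)-2-(2,2-dibromoethenyl)-7-methoxy-4H-chromen-4-one | COc1cc(OCc2ccccc2)c2c(=O)cc(C=C(Br)Br)oc2c1
F5 | step 5 | 5-(benzyloxy)-2-[(Z)-2-bromoethenyl]-7-methoxy-4H-chromen-4-one | COc1cc(OCc2ccccc2)c2c(=O)cc(/C=C\Br)oc2c1
F6 | step 9 | 1-[2,4-bis(benzyloxy)-6-hydroxyphenyl]-3-[4-(benzyloxy)phenyl]propane-1,3-dione | O=C(CC(=O)c1c(O)cc(OCc2ccccc2)cc1OCc1ccccc1)c1ccc(OCc2ccccc2)cc1
F7 | step 9 | 5,7-bis(benzyloxy)-2-[4-(benzyloxy)phenyl]-4H-chromen-4-one | O=c1cc(-c2ccc(OCc3ccccc3)cc2)oc2cc(OCc3ccccc3)cc(OCc3ccccc3)c12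
F8 | step 9 | 5,7-bis(benzyloxy)-2-[4-(benzyloxy)phenyl]-3-iodo-4H-chromen-4-one | O=c1c(I)c(-c2ccc(OCc3ccccc3)cc2)oc2cc(OCc3ccccc3)cc(OCc3ccccc3)c12
F9 | step 9 | 3-(tributylstannyl)but-3-en-2-one | CCCC[Sn](CCCC)(CCCC)C(=C)C(C)=O
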